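## Retrosynthetic overview

1. Target ⇒ primary alcohol 18 (O‑sulfation) ⇒ terminal alkene 15 + 4‑bromofuranone (B‑alkyl Suzuki); C13 comes from aldehyde 13 by catalytic SOMO α‑allylation.
2. Key disconnection, C4–C5 of ring A: decalin 12 ⇒ monocyclic diene 11, closed by an MHAT‑initiated 6‑endo radical cycloisomerisation that forms ring A, sets C5 and leaves the C1=C10 alkene.
3. 11 ⇒ enol triflate 8 + 4‑methylpent‑4‑enyl Grignard; 8 ⇒ ketone 6 ⇒ enone 4 by asymmetric methyl conjugate addition and enolate methylation (C8, C9).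
4. 4 ⇒ 2‑iodocyclohexenone + 3‑butenal dimethyl acetal (B‑alkyl Suzuki).
5. Ring order: ring B is bought as the cyclohexenone, ring A is made by the radical step, the butenolide ring is attached last.

Assumption: the target is wanted as the free hydrogen sulfate exactly as drawn (the sodium salt would simply omit the final H+ exchange).

Numbering used in the text: ring A = C1–C5, C10; ring B = C5–C10; C8 carries a methyl; C9 carries a methyl and the chain C11–C12–C13(CH2O)–C14–C15–C16–butenolide. Relative configuration read from the SMILES: H‑5, the C8 methyl and the C9 side chain are on one face; the C9 methyl and C4 are on the other.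

## Route

Step 1
Reactants: 1 4,4‑dimethoxybut‑1‑ene; 2 2‑iodocyclohex‑2‑en‑1‑one
Product: 4 2‑(4,4‑dimethoxybutyl)cyclohex‑2‑en‑1‑one, via 9‑(4,4‑dimethoxybutyl)‑9‑borabicyclo[3.3.1]nonane 3 (not isolated)
Conditions: 9‑BBN, THF, 0 °C→rt; then 2, PdCl2(dppf) (5 mol %), AsPh3, Cs2CO3, DMF/THF/H2O, rt
Reagents that add atoms: none
Why: anti‑Markovnikov hydroboration gives the primary alkylborane, which couples with the α‑iodoenone at room temperature in a B‑alkyl Suzuki–Miyaura reaction; no stereocentre is formed.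

Step 2
Reactants: 4 2‑(4,4‑dimethoxybutyl)cyclohex‑2‑en‑1‑one
Product: 6 (2S,3S)‑2‑(4,4‑dimethoxybutyl)‑2,3‑dimethylcyclohexan‑1‑one, via bromomagnesium (3S)‑2‑(4,4‑dimethoxybutyl)‑3‑methylcyclohex‑1‑en‑1‑olate 5 (not isolated)
Conditions: MeMgBr, Cu(OTf)2 (3 mol %), chiral imidazolinium NHC precursor (4 mol %, enantiomer giving the 3S adduct), Et2O, –30 °C; then MeI, DMPU, –30 °C→rt
Reagents that add atoms: methylmagnesium bromide C[Mg]Br; iodomethane CI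
Why: copper–NHC‑catalysed asymmetric conjugate addition sets C8 under ligand control, and the tetrasubstituted magnesium enolate is then methylated anti to the new C3 methyl (tandem conjugate addition–enolate alkylation), so the quaternary C9 has its methyl trans and its side chain cis to the C8 methyl.

Step 3
Reactants: 6 (2S,3S)‑2‑(4,4‑dimethoxybutyl)‑2,3‑dimethylcyclohexan‑1‑one
Product: 8 (5S,6S)‑6‑(4,4‑dimethoxybutyl)‑5,6‑dimethylcyclohex‑1‑en‑1‑yl trifluoromethanesulfonate, via potassium (5S,6S)‑6‑(4,4‑dimethoxybutyl)‑5,6‑dimethylcyclohex‑1‑en‑1‑olate 7 (not isolated)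
Conditions: KHMDS, THF, –78 °C; then PhNTf2, –78→0 °C
Reagents that add atoms: N‑phenylbis(trifluoromethanesulfonimide) O=S(=O)(N(c1ccccc1)S(=O)(=O)C(F)(F)F)C(F)(F)F
Why: C9 is quaternary, so only the C5 methylene can enolise and a single enolate is O‑triflated (enol triflate formation); the stereocentres are untouched.

Step 4
Reactants: 8 (5S,6S)‑6‑(4,4‑dimethoxybutyl)‑5,6‑dimethylcyclohex‑1‑en‑1‑yl trifluoromethanesulfonate; 9 5‑bromo‑2‑methylpent‑1‑ene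
Product: 11 (5S,6S)‑6‑(4,4‑dimethoxybutyl)‑5,6‑dimethyl‑1‑(4‑methylpent‑4‑en‑1‑yl)cyclohex‑1‑ene, via (4‑methylpent‑4‑en‑1‑yl)magnesium bromide 10 (not isolated)
Conditions: 9, Mg, THF, rt; then 8, Fe(acac)3 (5 mol %), THF/NMP, –30 °C
Reagents that add atoms: none
Why: iron‑catalysed Kumada‑type sp2–sp3 coupling of alkyl Grignards with alkenyl triflates is fast at low temperature, is little affected by the neighbouring quaternary carbon, and leaves the acetal and the remote alkene alone.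

Step 5
Reactants: 11 (5S,6S)‑6‑(4,4‑dimethoxybutyl)‑5,6‑dimethyl‑1‑(4‑methylpent‑4‑en‑1‑yl)cyclohex‑1‑ene
Product: 12 (1S,2S,4aR)‑1‑(4,4‑dimethoxybutyl)‑1,2,5,5‑tetramethyl‑1,2,3,4,4a,5,6,7‑octahydronaphthalene
Conditions: Co(salen‑tBu,tBu)Cl (5 mol %), PhSiH3 (10 mol %), PhH (0.02 M), rt, Ar
Reagents that add atoms: none
Why: Proposed new method: hydrogen‑atom transfer from the cobalt hydride to the 1,1‑disubstituted alkene gives the tertiary C4 radical, which closes 6‑endo onto C5 of the ring alkene (5‑exo would have to join two fully substituted carbons next to quaternary C9) on the face that carries only the C9 methyl, away from the C8 methyl and the C9 chain, giving the all‑equatorial chair (C5 = 4aR), and the tertiary C10 radical then returns H• to Co(II) from the open C1 methylene rather than the buried C5–H, fixing the alkene at C1=C10 and regenerating the hydride; the closest known reactions are the Co(salen)/silane MHAT cycloisomerisation of dienes (5‑exo) and MHAT‑initiated 6‑endo radical cyclisations.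

Step 6
Reactants: 12 (1S,2S,4aR)‑1‑(4,4‑dimethoxybutyl)‑1,2,5,5‑tetramethyl‑1,2,3,4,4a,5,6,7‑octahydronaphthalene
Product: 13 4‑[(1S,2S,4aR)‑1,2,5,5‑tetramethyl‑1,2,3,4,4a,5,6,7‑octahydronaphthalen‑1‑yl]butanal
Conditions: PPTS (cat.), acetone/H2O, 40 °C
Reagents that add atoms: water O
Why: acetal hydrolysis under weak acid is too mild to move the trisubstituted alkene or trigger a carbonyl‑ene reaction.

Step 7
Reactants: 13 4‑[(1S,2S,4aR)‑1,2,5,5‑tetramethyl‑1,2,3,4,4a,5,6,7‑octahydronaphthalen‑1‑yl]butanal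
Product: 15 (2R)‑2‑{2‑[(1S,2S,4aR)‑1,2,5,5‑tetramethyl‑1,2,3,4,4a,5,6,7‑octahydronaphthalen‑1‑yl]ethyl}pent‑4‑en‑1‑ol, via (2R)‑2‑{2‑[(1S,2S,4aR)‑1,2,5,5‑tetramethyl‑1,2,3,4,4a,5,6,7‑octahydronaphthalen‑1‑yl]ethyl}pent‑4‑enal 14 (not isolated)
Conditions: allylSiMe3, (2S,5S)‑5‑benzyl‑2‑tert‑butyl‑3‑methylimidazolidin‑4‑one·TFA (20 mol %), CAN (2 equiv), NaHCO3, H2O, DME, –20 °C; then NaBH4, MeOH, 0 °C
Reagents that add atoms: allyltrimethylsilane C=CC[Si](C)(C)C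
Why: in SOMO organocatalysis the chiral enamine is oxidised by CAN to a radical cation that the allylsilane attacks on its open Si face, which sets C13 under catalyst control independently of the distant decalin centres, and immediate borohydride reduction prevents epimerisation of the α‑chiral aldehyde (the 2R descriptor of 14 and 15 is the same spatial arrangement as 13S in the target).

Step 8
Reactants: 15 (2R)‑2‑{2‑[(1S,2S,4aR)‑1,2,5,5‑tetramethyl‑1,2,3,4,4a,5,6,7‑octahydronaphthalen‑1‑yl]ethyl}pent‑4‑en‑1‑ol; 16 4‑bromofuran‑2(5H)‑one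
Product: 18 4‑[(4S)‑4‑(hydroxymethyl)‑6‑[(1S,2S,4aR)‑1,2,5,5‑tetramethyl‑1,2,3,4,4a,5,6,7‑octahydronaphthalen‑1‑yl]hexyl]furan‑2(5H)‑one, via 9‑[(4S)‑4‑{[(9‑borabicyclo[3.3.1]nonan‑9‑yl)oxy]methyl}‑6‑[(1S,2S,4aR)‑1,2,5,5‑tetramethyl‑1,2,3,4,4a,5,6,7‑octahydronaphthalen‑1‑yl]hexyl]‑9‑borabicyclo[3.3.1]nonane 17 (not isolated)
Conditions: 9‑BBN (2.5 equiv), THF, rt; then 16, PdCl2(dppf) (5 mol %), AsPh3, aq. K3PO4, DMF, rt
Reagents that add atoms: none
Why: 9‑BBN hydroborates only the monosubstituted alkene (the hindered C1=C10 alkene is inert and the hydroxyl is held as a borinate that hydrolyses on work‑up), and B‑alkyl Suzuki–Miyaura coupling with the β‑bromobutenolide gives the 4‑alkylbutenolide directly.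

Step 9
Reactants: 18 4‑[(4S)‑4‑(hydroxymethyl)‑6‑[(1S,2S,4aR)‑1,2,5,5‑tetramethyl‑1,2,3,4,4a,5,6,7‑octahydronaphthalen‑1‑yl]hexyl]furan‑2(5H)‑one
Product: 19 (2S)‑5‑(5‑oxo‑2,5‑dihydrofuran‑3‑yl)‑2‑{2‑[(1S,2S,4aR)‑1,2,5,5‑tetramethyl‑1,2,3,4,4a,5,6,7‑octahydronaphthalen‑1‑yl]ethyl}pentyl hydrogen sulfate
Conditions: SO3·pyridine, pyridine, 0 °C→rt; then Dowex 50W (H+), MeOH/H2O, 0 °C, lyophilise
Reagents that add atoms: sulfur trioxide–pyridine complex [O-]S(=O)(=O)[n+]1ccccc1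
Why: O‑sulfation of the only hydroxyl with SO3·pyridine is mild enough for the butenolide and the alkene, and cold H+ exchange releases the free hydrogen sulfate.

## Compound list

1 | 4,4‑dimethoxybut‑1‑ene (3‑butenal dimethyl acetal) | C=CCC(OC)OC | starting material
2 | 2‑iodocyclohex‑2‑en‑1‑one | O=C1CCCC=C1I | starting material
3 | 9‑(4,4‑dimethoxybutyl)‑9‑borabicyclo[3.3.1]nonane | COC(OC)CCCCB1C2CCCC1CCC2 | intermediate (not isolated)
4 | 2‑(4,4‑dimethoxybutyl)cyclohex‑2‑en‑1‑one | O=C1CCCC=C1CCCC(OC)OC | intermediate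
5 | bromomagnesium (3S)‑2‑(4,4‑dimethoxybutyl)‑3‑methylcyclohex‑1‑en‑1‑olate | C[C@H]1CCCC(O[Mg]Br)=C1CCCC(OC)OC | intermediate (not isolated)
6 | (2S,3S)‑2‑(4,4‑dimethoxybutyl)‑2,3‑dimethylcyclohexan‑1‑one | C[C@H]1CCCC(=O)[C@@]1(C)CCCC(OC)OC | intermediate
7 | potassium (5S,6S)‑6‑(4,4‑dimethoxybutyl)‑5,6‑dimethylcyclohex‑1‑en‑1‑olate | C[C@H]1CCC=C([O-])[C@@]1(C)CCCC(OC)OC.[K+] | intermediate (not isolated)
8 | (5S,6S)‑6‑(4,4‑dimethoxybutyl)‑5,6‑dimethylcyclohex‑1‑en‑1‑yl trifluoromethanesulfonate | C[C@H]1CCC=C(OS(=O)(=O)C(F)(F)F)[C@@]1(C)CCCC(OC)OC | intermediate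
9 | 5‑bromo‑2‑methylpent‑1‑ene | C=C(C)CCCBr | starting material
10 | (4‑methylpent‑4‑en‑1‑yl)magnesium bromide | C=C(C)CCC[Mg]Br | intermediate (not isolated)
11 | (5S,6S)‑6‑(4,4‑dimethoxybutyl)‑5,6‑dimethyl‑1‑(4‑methylpent‑4‑en‑1‑yl)cyclohex‑1‑ene | C[C@H]1CCC=C(CCCC(C)=C)[C@@]1(C)CCCC(OC)OC | intermediate
12 | (1S,2S,4aR)‑1‑(4,4‑dimethoxybutyl)‑1,2,5,5‑tetramethyl‑1,2,3,4,4a,5,6,7‑octahydronaphthalene | C[C@H]1CC[C@H]2C(=CCCC2(C)C)[C@@]1(C)CCCC(OC)OC | intermediate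
13 | 4‑[(1S,2S,4aR)‑1,2,5,5‑tetramethyl‑1,2,3,4,4a,5,6,7‑octahydronaphthalen‑1‑yl]butanal | C[C@H]1CC[C@H]2C(=CCCC2(C)C)[C@@]1(C)CCCC=O | intermediate
14 | (2R)‑2‑{2‑[(1S,2S,4aR)‑1,2,5,5‑tetramethyl‑1,2,3,4,4a,5,6,7‑octahydronaphthalen‑1‑yl]ethyl}pent‑4‑enal | C[C@H]1CC[C@H]2C(=CCCC2(C)C)[C@@]1(C)CC[C@H](CC=C)C=O | intermediate (not isolated)
15 | (2R)‑2‑{2‑[(1S,2S,4aR)‑1,2,5,5‑tetramethyl‑1,2,3,4,4a,5,6,7‑octahydronaphthalen‑1‑yl]ethyl}pent‑4‑en‑1‑ol | C[C@H]1CC[C@H]2C(=CCCC2(C)C)[C@@]1(C)CC[C@H](CC=C)CO | intermediate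
16 | 4‑bromofuran‑2(5H)‑one | BrC1=CC(=O)OC1 | starting material
17 | 9‑[(4S)‑4‑{[(9‑borabicyclo[3.3.1]nonan‑9‑yl)oxy]methyl}‑6‑[(1S,2S,4aR)‑1,2,5,5‑tetramethyl‑1,2,3,4,4a,5,6,7‑octahydronaphthalen‑1‑yl]hexyl]‑9‑borabicyclo[3.3.1]nonane | C[C@H]1CC[C@H]2C(=CCCC2(C)C)[C@@]1(C)CC[C@H](CCCB1C2CCCC1CCC2)COB1C2CCCC1CCC2 | intermediate (not isolated)
18 | 4‑[(4S)‑4‑(hydroxymethyl)‑6‑[(1S,2S,4aR)‑1,2,5,5‑tetramethyl‑1,2,3,4,4a,5,6,7‑octahydronaphthalen‑1‑yl]hexyl]furan‑2(5H)‑one | C[C@H]1CC[C@H]2C(=CCCC2(C)C)[C@@]1(C)CC[C@H](CCCC1=CC(=O)OC1)CO | intermediate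
19 | (2S)‑5‑(5‑oxo‑2,5‑dihydrofuran‑3‑yl)‑2‑{2‑[(1S,2S,4aR)‑1,2,5,5‑tetramethyl‑1,2,3,4,4a,5,6,7‑octahydronaphthalen‑1‑yl]ethyl}pentyl hydrogen sulfate | C[C@H]1CC[C@H]2C(=CCCC2(C)C)[C@@]1(C)CC[C@H](CCCC1=CC(=O)OC1)COS(=O)(=O)O | target

## Count and risks

Total step count: 9. Longest linear sequence: 9 steps (1/2 → 19); every other input is bought.

Steps most likely to fail, in order:

Step 5. The cobalt hydride may only isomerise the 1,1‑disubstituted alkene; the C10 radical may lose H from C5 to give the Δ5(10) alkene; the face selectivity at C5 rests on a steric argument and may be modest; some 5‑exo spiro product is possible. The fallback sets out from 6 and comes back at 12, and puts C5 under thermodynamic control. Ketone 6 is deprotonated with LDA and added to acetone to give the aldol adduct (2S,3S)‑2‑(4,4‑dimethoxybutyl)‑6‑(2‑hydroxypropan‑2‑yl)‑2,3‑dimethylcyclohexan‑1‑one F1. Dehydration (MsCl, Et3N, then DBU) gives the conjugated (2S,3S)‑2‑(4,4‑dimethoxybutyl)‑2,3‑dimethyl‑6‑(propan‑2‑ylidene)cyclohexan‑1‑one F2. Copper‑catalysed conjugate addition of but‑3‑enylmagnesium bromide (CuBr·SMe2, THF, –40 °C) builds the quaternary C4, and NaOMe/MeOH equilibration of the α‑centre puts the tert‑alkyl group equatorial, which is the target configuration, giving (2S,3S,6R)‑2‑(4,4‑dimethoxybutyl)‑2,3‑dimethyl‑6‑(2‑methylhex‑5‑en‑2‑yl)cyclohexan‑1‑one F3. Ozonolysis (O3, CH2Cl2/pyridine, –78 °C; Me2S) gives 4‑[(1R,3S,4S)‑3‑(4,4‑dimethoxybutyl)‑3,4‑dimethyl‑2‑oxocyclohexyl]‑4‑methylpentanal F4. Intramolecular McMurry coupling (TiCl3(DME)1.5, Zn–Cu, DME, reflux, slow addition) is still a ketyl‑radical C–C coupling, but of C1 with C10; it closes ring A with the alkene fixed at C1=C10 and gives 12.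

Step 2. Methyl Grignard reagents are the least selective partners in copper‑catalysed asymmetric conjugate addition, and the magnesium enolate may methylate sluggishly; every later stereocentre depends on this ee. The fallback sets out from 1 (hydroborated to 3 as in step 1) and comes back at 6, and lets a hydride rather than a methyl group create C8. 3‑Methylcyclohex‑2‑en‑1‑one is iodinated (I2, pyridine, CH2Cl2) to 2‑iodo‑3‑methylcyclohex‑2‑en‑1‑one F5. Suzuki coupling with borane 3 under the step‑1 conditions gives 2‑(4,4‑dimethoxybutyl)‑3‑methylcyclohex‑2‑en‑1‑one F6. Copper hydride asymmetric conjugate reduction (Cu(OAc)2, DTBM‑SEGPHOS enantiomer giving 3S, Ph2SiH2, toluene) gives {[(3S)‑2‑(4,4‑dimethoxybutyl)‑3‑methylcyclohex‑1‑en‑1‑yl]oxy}diphenylsilane F7. Fluoride activation (TBAT) and MeI then methylate anti to the C3 methyl and give 6.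

Step 7. The C13 centre is set by the catalyst alone, so the diastereomer ratio equals the catalyst er and the C13 epimer will be hard to remove; CAN might also touch the ring alkene. The fallback sets out from 13 and comes back at 14, which is reduced to 15 as before; it replaces the radical allylation by a polar aza‑enolate alkylation with a stoichiometric auxiliary. Aldehyde 13 is condensed with RAMP to (E)‑N‑[(2R)‑2‑(methoxymethyl)pyrrolidin‑1‑yl]‑4‑[(1S,2S,4aR)‑1,2,5,5‑tetramethyl‑1,2,3,4,4a,5,6,7‑octahydronaphthalen‑1‑yl]butan‑1‑imine F8. Deprotonation (LDA, THF, 0 °C) and allyl bromide at –100 °C give (E,2R)‑N‑[(2R)‑2‑(methoxymethyl)pyrrolidin‑1‑yl]‑2‑{2‑[(1S,2S,4aR)‑1,2,5,5‑tetramethyl‑1,2,3,4,4a,5,6,7‑octahydronaphthalen‑1‑yl]ethyl}pent‑4‑en‑1‑imine F9. Two‑phase cleavage with aqueous oxalic acid releases 14 without racemisation.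

Further compounds
F1 | step 5 | (2S,3S)‑2‑(4,4‑dimethoxybutyl)‑6‑(2‑hydroxypropan‑2‑yl)‑2,3‑dimethylcyclohexan‑1‑one | C[C@H]1CCC(C(C)(C)O)C(=O)[C@@]1(C)CCCC(OC)OC
F2 | step 5 | (2S,3S)‑2‑(4,4‑dimethoxybutyl)‑2,3‑dimethyl‑6‑(propan‑2‑ylidene)cyclohexan‑1‑one | C[C@H]1CCC(=C(C)C)C(=O)[C@@]1(C)CCCC(OC)OC
F3 | step 5 | (2S,3S,6R)‑2‑(4,4‑dimethoxybutyl)‑2,3‑dimethyl‑6‑(2‑methylhex‑5‑en‑2‑yl)cyclohexan‑1‑one | C[C@H]1CC[C@H](C(C)(C)CCC=C)C(=O)[C@@]1(C)CCCC(OC)OC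
F4 | step 5 | 4‑[(1R,3S,4S)‑3‑(4,4‑dimethoxybutyl)‑3,4‑dimethyl‑2‑oxocyclohexyl]‑4‑methylpentanal | C[C@H]1CC[C@H](C(C)(C)CCC=O)C(=O)[C@@]1(C)CCCC(OC)OC
F5 | step 2 | 2‑iodo‑3‑methylcyclohex‑2‑en‑1‑one | CC1=C(I)C(=O)CCC1
F6 | step 2 | 2‑(4,4‑dimethoxybutyl)‑3‑methylcyclohex‑2‑en‑1‑one | CC1=C(CCCC(OC)OC)C(=O)CCC1
F7 | step 2 | {[(3S)‑2‑(4,4‑dimethoxybutyl)‑3‑methylcyclohex‑1‑en‑1‑yl]oxy}diphenylsilane | C[C@H]1CCCC(O[SiH](c2ccccc2)c2ccccc2)=C1CCCC(OC)OC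
F8 | step 7 | (E)‑N‑[(2R)‑2‑(methoxymethyl)pyrrolidin‑1‑yl]‑4‑[(1S,2S,4aR)‑1,2,5,5‑tetramethyl‑1,2,3,4,4a,5,6,7‑octahydronaphthalen‑1‑yl]butan‑1‑imine | C[C@H]1CC[C@H]2C(=CCCC2(C)C)[C@@]1(C)CCC/C=N/N1CCC[C@@H]1COC
F9 | step 7 | (E,2R)‑N‑[(2R)‑2‑(methoxymethyl)pyrrolidin‑1‑yl]‑2‑{2‑[(1S,2S,4aR)‑1,2,5,5‑tetramethyl‑1,2,3,4,4a,5,6,7‑octahydronaphthalen‑1‑yl]ethyl}pent‑4‑en‑1‑imine | C[C@H]1CC[C@H]2C(=CCCC2(C)C)[C@@]1(C)CC[C@H](CC=C)/C=N/N1CCC[C@@H]1COC
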